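The methylene bridge is treated as a formaldehyde-level carbon lodged between two 4-hydroxy-2-pyranone rings. Everything rests on cutting the bond between this CH2 and C3 of the pyranone ring that hangs on the tetralone: that C3, flanked by the lactone C2 carbonyl and the C4 enol, is a soft carbon nucleophile. The key step releases a 3-methylidenepyran-2,4-dione from the Mannich base of the naphthyl pyranone and lets the unprotected, enantiopure tetralone pyranone add to it, joining the halves in one operation. Both halves come from one intermediate, since the naphthalene is the dehydrated, aromatized tetralone; its stereocentres are set by a C1 carbinol relay.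

Key step: step 15

Remark 1: all bicyclic intermediates use the tetralone numbering of the target half (C1 carbonyl carbon, C3 carbinol, C4 methine, C8 phenol carbon).
Remark 2: the facial sense of the phosphoric acid in step 4 is assigned by analogy with simple aryl aldehydes; if it is reversed for this 2,6-disubstituted aldehyde, the enantiomeric acid is used and nothing else changes.

Step 1
Reactants: 1 2-bromo-6-hydroxybenzaldehyde
Product: 2 2-(benzyloxy)-6-bromobenzaldehyde
Conditions: BnBr, K2CO3, DMF, rt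
Reagents that add atoms: benzyl bromide, BrCc1ccccc1
Why: Williamson etherification of the phenoxide; benzyl is chosen because its final hydrogenolysis frees only toluene, whereas acetal-type groups would release formaldehyde equivalents that the pyranone would capture.

Step 2
Reactants: 2 2-(benzyloxy)-6-bromobenzaldehyde
Product: 3 2-(benzyloxy)-6-ethenylbenzaldehyde
Conditions: vinylboronic acid pinacol ester, Pd(PPh3)4 (cat.), K2CO3, 1,4-dioxane/H2O, 90 °C
Reagents that add atoms: 4,4,5,5-tetramethyl-2-vinyl-1,3,2-dioxaborolane, C=CB1OC(C)(C)C(C)(C)O1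
Why: Suzuki–Miyaura coupling of the aryl bromide installs the styrene carbon that becomes C4, the aldehyde and the benzyl ether being inert.

Step 3
Reactants: 4 (3-bromoprop-1-en-2-yl)benzene
Product: 5 4,4,5,5-tetramethyl-2-(2-phenylprop-2-en-1-yl)-1,3,2-dioxaborolane
Conditions: B2pin2, Pd2(dba)3 (cat.), THF, 60 °C
Reagents that add atoms: bis(pinacolato)diboron, CC1(C)OB(OC1(C)C)B1OC(C)(C)C(C)(C)O1
Why: palladium-catalysed borylation of an allylic bromide (pi-allyl formation, transmetalation with the diboron, reductive elimination) gives the 2-substituted allylboronate.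

Step 4
Reactants: 3 2-(benzyloxy)-6-ethenylbenzaldehyde; 5 4,4,5,5-tetramethyl-2-(2-phenylprop-2-en-1-yl)-1,3,2-dioxaborolane
Product: 6 (1S)-1-[2-(benzyloxy)-6-ethenylphenyl]-3-phenylbut-3-en-1-ol
Conditions: (S)-TRIP (3,3'-bis(2,4,6-triisopropylphenyl)-BINOL hydrogen phosphate, 5 mol %), toluene, −30 °C → rt; aq. work-up
Reagents that add atoms: none
Why: chiral phosphoric acid-catalysed allylboration through a closed chair transition state in which the acid binds the boronate oxygen and the formyl hydrogen, so that the allyl group should be delivered to the Si face and set C1 as S.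

Step 5
Reactants: 6 (1S)-1-[2-(benzyloxy)-6-ethenylphenyl]-3-phenylbut-3-en-1-ol
Product: 7 (1S)-8-(benzyloxy)-3-phenyl-1,2-dihydronaphthalen-1-ol
Conditions: second-generation Grubbs catalyst (5 mol %), toluene, 60 °C
Reagents that add atoms: none
Why: ring-closing metathesis of the styrene with the 1,1-disubstituted alkene closes the six-membered ring as the C3=C4 trisubstituted alkene with loss of ethene, under neutral conditions that spare the acid-labile benzylic homoallylic alcohol.

Step 6
Reactants: 7 (1S)-8-(benzyloxy)-3-phenyl-1,2-dihydronaphthalen-1-ol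
Product: 8 (1S,3S,4S)-8-(benzyloxy)-3,4-epoxy-3-phenyl-1,2,3,4-tetrahydronaphthalen-1-ol (epoxide oxygen cis to the C1 hydroxyl)
Conditions: VO(acac)2 (cat.), t-BuOOH (in decane), CH2Cl2, 0 °C → rt
Reagents that add atoms: tert-butyl hydroperoxide, CC(C)(C)OO
Why: hydroxyl-directed vanadium-catalysed epoxidation of a cyclic homoallylic alcohol, in which the vanadate ester of the pseudoaxial C1 hydroxyl delivers oxygen to its own face, so that the C1 stereocenter sets C3 and C4.

Step 7
Reactants: 8 (1S,3S,4S)-8-(benzyloxy)-3,4-epoxy-3-phenyl-1,2,3,4-tetrahydronaphthalen-1-ol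
Product: 9 (1S,3R,4R)-8-(benzyloxy)-4-ethynyl-3-phenyl-1,2,3,4-tetrahydronaphthalene-1,3-diol (1-OH and 3-OH cis; ethynyl trans to 3-OH)
Conditions: lithium acetylide–ethylenediamine complex (4 equiv), DMSO, rt; then H2O
Reagents that add atoms: lithium acetylide–ethylenediamine complex, [Li+].[C-]#C.NCCN
Why: Lewis-acid-free SN2 opening of the epoxide at the secondary benzylic C4 (the quaternary C3 is blocked; trans-diaxial Fürst–Plattner mode) with inversion, which places the ethynyl group trans to the C3 hydroxyl and cis to phenyl.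

Step 8
Reactants: 9 (1S,3R,4R)-8-(benzyloxy)-4-ethynyl-3-phenyl-1,2,3,4-tetrahydronaphthalene-1,3-diol
Product: 10 3-[(1R,2R,4S)-5-(benzyloxy)-2,4-dihydroxy-2-phenyl-1,2,3,4-tetrahydronaphthalen-1-yl]prop-2-ynal
Conditions: n-BuLi (3.1 equiv), THF, −78 °C; DMF, −78 → 0 °C; reverse quench into cold aq. KH2PO4
Reagents that add atoms: N,N-dimethylformamide, CN(C)C=O
Why: formylation of the lithium acetylide (the two lithium alkoxides do not react with DMF) with buffered release of the ynal, so that no base meets the acidic propargylic C4–H once the acceptor is in place.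

Step 9
Reactants: 10 3-[(1R,2R,4S)-5-(benzyloxy)-2,4-dihydroxy-2-phenyl-1,2,3,4-tetrahydronaphthalen-1-yl]prop-2-ynal
Product: 11 tert-butyl 5-[(1R,2R,4S)-5-(benzyloxy)-2,4-dihydroxy-2-phenyl-1,2,3,4-tetrahydronaphthalen-1-yl]-3-hydroxypent-4-ynoate (both epimers at the chain carbinol)
Conditions: t-BuOAc, LDA (4 equiv each), THF, −78 °C; then 10, −78 °C; AcOH quench
Reagents that add atoms: tert-butyl acetate, CC(=O)OC(C)(C)C
Why: acetate aldol addition of the lithium ester enolate to the ynal carbonyl, which at −78 °C should outrun gamma-deprotonation; the new carbinol forms as both epimers, which is immaterial because step 10 oxidises it.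

Step 10
Reactants: 11 tert-butyl 5-[(1R,2R,4S)-5-(benzyloxy)-2,4-dihydroxy-2-phenyl-1,2,3,4-tetrahydronaphthalen-1-yl]-3-hydroxypent-4-ynoate
Product: 12 tert-butyl 5-[(1R,2R)-5-(benzyloxy)-2-hydroxy-4-oxo-2-phenyl-1,2,3,4-tetrahydronaphthalen-1-yl]-3-oxopent-4-ynoate
Conditions: Dess–Martin periodinane (3 equiv), CH2Cl2, 0 °C → rt
Reagents that add atoms: none
Why: Dess–Martin oxidation converts both secondary alcohols at once (propargylic carbinol to the ynone, C1 benzylic carbinol to the tetralone ketone, which erases the relay stereocenter), while the tertiary C3 alcohol cannot be oxidised.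

Step 11
Reactants: 12 tert-butyl 5-[(1R,2R)-5-(benzyloxy)-2-hydroxy-4-oxo-2-phenyl-1,2,3,4-tetrahydronaphthalen-1-yl]-3-oxopent-4-ynoate
Product: 13 (3R,4R)-8-(benzyloxy)-3-hydroxy-4-(4-hydroxy-2-oxo-2H-pyran-6-yl)-3-phenyl-3,4-dihydronaphthalen-1(2H)-one
Conditions: (SPhos)AuNTf2 (5 mol %), MeNO2/AcOH (4:1), rt
Reagents that add atoms: none
Why: gold-catalysed 6-endo-dig cyclisation of a 3-oxo-4-ynoic tert-butyl ester (ester carbonyl oxygen attacks the activated alkyne carbon remote from the ketone, tert-butyl leaves as isobutene, protodeauration) builds the 4-hydroxy-2-pyranone without base, so the beta-hydroxy ketone and C4 stay intact.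

Step 12
Reactants: 13 (3R,4R)-8-(benzyloxy)-3-hydroxy-4-(4-hydroxy-2-oxo-2H-pyran-6-yl)-3-phenyl-3,4-dihydronaphthalen-1(2H)-one
Product: 14 (3R,4R)-3,8-dihydroxy-4-(4-hydroxy-2-oxo-2H-pyran-6-yl)-3-phenyl-3,4-dihydronaphthalen-1(2H)-one
Conditions: H2 (1 atm), Pd/C, EtOAc, rt, stopped at full conversion
Reagents that add atoms: none
Why: neutral hydrogenolysis of the aryl benzyl ether, expected to outpace reduction of the hindered trisubstituted pyranone C5=C6 bond and of the aryl ketone.

Step 13
Reactants: 14 (3R,4R)-3,8-dihydroxy-4-(4-hydroxy-2-oxo-2H-pyran-6-yl)-3-phenyl-3,4-dihydronaphthalen-1(2H)-one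
Product: 16 6-(4,5-dihydroxy-2-phenylnaphthalen-1-yl)-4-hydroxy-2H-pyran-2-one, via enone 15 (not isolated)
Conditions: about half of 14, p-TsOH·H2O (cat.), toluene, 80 °C, argon
Reagents that add atoms: none
Why: acid-catalysed dehydration of the tertiary benzylic beta-hydroxy ketone gives the cross-conjugated enone, which tautomerises at once to the naphthalen-1-ol with aromatisation as driving force, both stereocenters being lost on purpose.

Step 14
Reactants: 16 6-(4,5-dihydroxy-2-phenylnaphthalen-1-yl)-4-hydroxy-2H-pyran-2-one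
Product: 17 3-[(dimethylamino)methyl]-6-(4,5-dihydroxy-2-phenylnaphthalen-1-yl)-4-hydroxy-2H-pyran-2-one
Conditions: Eschenmoser's salt (1.0 equiv), MeCN, 0 °C → rt; then aq. NaHCO3 (1 equiv); product collected as the inner salt
Reagents that add atoms: N,N-dimethylmethyleneiminium iodide, C=[N+](C)C.[I-]
Why: Mannich reaction at C3 of the 4-hydroxy-2-pyranone, the most nucleophilic carbon of 16 without added base (the naphthol carbons need base or heat), with one equivalent of iminium salt to avoid a second aminomethylation.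

Step 15
Reactants: 17 3-[(dimethylamino)methyl]-6-(4,5-dihydroxy-2-phenylnaphthalen-1-yl)-4-hydroxy-2H-pyran-2-one; 14 (3R,4R)-3,8-dihydroxy-4-(4-hydroxy-2-oxo-2H-pyran-6-yl)-3-phenyl-3,4-dihydronaphthalen-1(2H)-one
Product: 19 wailupemycin I, via methylidene dione 18 (not isolated)
Conditions: 17 (1.1 equiv), 14 (1.0 equiv), MeCN, 50 °C, slow argon stream to carry off Me2NH
Reagents that add atoms: none
Why: Warming the zwitterionic Mannich base 17 should expel dimethylamine by an E1cB pathway and unveil the 3-methylidenepyran-2,4-dione 18, a vinylogous acyl ortho-quinone methide whose exocyclic CH2 is a strong Michael acceptor; C3 of the 4-hydroxy-2-pyranone ring of 14 adds to it and the adduct tautomerises to the bis-enol 19. The closest known reaction type is the Mannich-base (ortho-quinone-methide) alkylation of 4-hydroxycoumarins and 4-hydroxy-6-methyl-2-pyranone that leads to dicoumarol-type and mixed methylene-bridged bis(1,3-dicarbonyl) compounds. No ring is closed and no stereocenter is created; C3 and C4 of the tetralone are not touched, because the acidic pyranone hydroxyl (pKa about 5) buffers the amine and the temperature stays below that of the dehydration in step 13. The step needs cross-selectivity over both symmetrical dimers and C- over O-alkylation: the first is secured by carrying the one-carbon unit only on the isolated naphthyl partner, so that no free formaldehyde equivalent meets 14, the second by the reversibility of O-attack and by C3 being the only carbon flanked by both the C2 carbonyl and the C4 enol. The peri-hydrogen-bonded 8-OH ring, the naphthalenediol carbons and the ketone alpha-carbon are much weaker carbon nucleophiles under these conditions.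

Compound list
1 | 2-bromo-6-hydroxybenzaldehyde | O=Cc1c(O)cccc1Br | starting material
2 | 2-(benzyloxy)-6-bromobenzaldehyde | O=Cc1c(OCc2ccccc2)cccc1Br | intermediate
3 | 2-(benzyloxy)-6-ethenylbenzaldehyde | O=Cc1c(OCc2ccccc2)cccc1C=C | intermediate
4 | (3-bromoprop-1-en-2-yl)benzene (alpha-(bromomethyl)styrene) | C=C(CBr)c1ccccc1 | starting material
5 | 4,4,5,5-tetramethyl-2-(2-phenylprop-2-en-1-yl)-1,3,2-dioxaborolane | C=C(CB1OC(C)(C)C(C)(C)O1)c1ccccc1 | intermediate
6 | (1S)-1-[2-(benzyloxy)-6-ethenylphenyl]-3-phenylbut-3-en-1-ol | O[C@@H](CC(=C)c1ccccc1)c1c(OCc2ccccc2)cccc1C=C | intermediate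
7 | (1S)-8-(benzyloxy)-3-phenyl-1,2-dihydronaphthalen-1-ol | O[C@H]1CC(c2ccccc2)=Cc2cccc(OCc3ccccc3)c21 | intermediate
8 | (1S,3S,4S)-8-(benzyloxy)-3,4-epoxy-3-phenyl-1,2,3,4-tetrahydronaphthalen-1-ol, epoxide cis to 1-OH | O[C@H]1C[C@@]2(c3ccccc3)O[C@H]2c2cccc(OCc3ccccc3)c21 | intermediate
9 | (1S,3R,4R)-8-(benzyloxy)-4-ethynyl-3-phenyl-1,2,3,4-tetrahydronaphthalene-1,3-diol | O[C@H]1C[C@](O)(c2ccccc2)[C@H](C#C)c2cccc(OCc3ccccc3)c21 | intermediate
10 | 3-[(1R,2R,4S)-5-(benzyloxy)-2,4-dihydroxy-2-phenyl-1,2,3,4-tetrahydronaphthalen-1-yl]prop-2-ynal | O[C@H]1C[C@](O)(c2ccccc2)[C@H](C#CC=O)c2cccc(OCc3ccccc3)c21 | intermediate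
11 | tert-butyl 5-[(1R,2R,4S)-5-(benzyloxy)-2,4-dihydroxy-2-phenyl-1,2,3,4-tetrahydronaphthalen-1-yl]-3-hydroxypent-4-ynoate, both epimers at the chain carbinol | O[C@H]1C[C@](O)(c2ccccc2)[C@H](C#CC(O)CC(=O)OC(C)(C)C)c2cccc(OCc3ccccc3)c21 | intermediate
12 | tert-butyl 5-[(1R,2R)-5-(benzyloxy)-2-hydroxy-4-oxo-2-phenyl-1,2,3,4-tetrahydronaphthalen-1-yl]-3-oxopent-4-ynoate | O=C1C[C@](O)(c2ccccc2)[C@H](C#CC(=O)CC(=O)OC(C)(C)C)c2cccc(OCc3ccccc3)c21 | intermediate
13 | (3R,4R)-8-(benzyloxy)-3-hydroxy-4-(4-hydroxy-2-oxo-2H-pyran-6-yl)-3-phenyl-3,4-dihydronaphthalen-1(2H)-one | O=C1C[C@](O)(c2ccccc2)[C@H](c2cc(O)cc(=O)o2)c2cccc(OCc3ccccc3)c21 | intermediate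
14 | (3R,4R)-3,8-dihydroxy-4-(4-hydroxy-2-oxo-2H-pyran-6-yl)-3-phenyl-3,4-dihydronaphthalen-1(2H)-one (3-OH trans to the pyranone) | O=C1C[C@](O)(c2ccccc2)[C@H](c2cc(O)cc(=O)o2)c2cccc(O)c21 | intermediate
15 | (4S)-8-hydroxy-4-(4-hydroxy-2-oxo-2H-pyran-6-yl)-3-phenylnaphthalen-1(4H)-one | O=C1C=C(c2ccccc2)[C@H](c2cc(O)cc(=O)o2)c2cccc(O)c21 | intermediate (not isolated)
16 | 6-(4,5-dihydroxy-2-phenylnaphthalen-1-yl)-4-hydroxy-2H-pyran-2-one | O=c1cc(O)cc(-c2c(-c3ccccc3)cc(O)c3c(O)cccc23)o1 | intermediate
17 | 3-[(dimethylamino)methyl]-6-(4,5-dihydroxy-2-phenylnaphthalen-1-yl)-4-hydroxy-2H-pyran-2-one | CN(C)Cc1c(O)cc(-c2c(-c3ccccc3)cc(O)c3c(O)cccc23)oc1=O | intermediate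
18 | 6-(4,5-dihydroxy-2-phenylnaphthalen-1-yl)-3-methylidene-2H-pyran-2,4(3H)-dione | C=C1C(=O)C=C(-c2c(-c3ccccc3)cc(O)c3c(O)cccc23)OC1=O | intermediate (not isolated)
19 | wailupemycin I: 6-[(1R,2R)-2,5-dihydroxy-4-oxo-2-phenyl-1,2,3,4-tetrahydronaphthalen-1-yl]-3-{[6-(4,5-dihydroxy-2-phenylnaphthalen-1-yl)-4-hydroxy-2-oxo-2H-pyran-3-yl]methyl}-4-hydroxy-2H-pyran-2-one | O=C1C[C@](O)(c2ccccc2)[C@H](c2cc(O)c(Cc3c(O)cc(-c4c(-c5ccccc5)cc(O)c5c(O)cccc45)oc3=O)c(=O)o2)c2cccc(O)c21 | target

Total step count: 15.
Longest linear sequence: 14 steps (from 1 through steps 1, 2 and 4 to 15; step 3 is a side branch).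

Steps most likely to fail

1. Step 15. The one-carbon unit may be transferred between the two pyranones by retro-Mannich cleavage, which would give both symmetrical dimers, and amine or heat may promote loss of water from the tetralone half. The fallback separates bond formation from adjustment of the oxidation level and uses known oxonol-type chemistry. It sets out from 16: condensation with triethyl orthoformate and aniline (2-propanol, 80 °C) should give 6-(4,5-dihydroxy-2-phenylnaphthalen-1-yl)-3-[(phenylamino)methylidene]-2H-pyran-2,4(3H)-dione F1. F1 and 14 in AcOH at rt should exchange aniline for C3 of 14 and give the methine-bridged bis-pyranone F2 (exocyclic double-bond geometry of F1 and F2 not fixed, the tautomers interconvert). Conjugate transfer hydrogenation of F2 with Hantzsch ester (CH2Cl2, rt) comes back to the route at 19.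

2. Step 7. Substitution next to a quaternary centre may be slow, so that base-induced isomerisation of the epoxide or attack at the wrong carbon competes. The fallback uses a soft, weakly basic nucleophile and sets out from 8: vinylmagnesium bromide with catalytic CuI (THF, −30 °C) should open the epoxide at C4 to (1S,3R,4R)-8-(benzyloxy)-4-ethenyl-3-phenyl-1,2,3,4-tetrahydronaphthalene-1,3-diol F3. Ozonolysis (O3, CH2Cl2/MeOH, −78 °C; Me2S) should give (1R,2R,4S)-5-(benzyloxy)-2,4-dihydroxy-2-phenyl-1,2,3,4-tetrahydronaphthalene-1-carbaldehyde F4. Ohira–Bestmann homologation (dimethyl (1-diazo-2-oxopropyl)phosphonate, K2CO3, MeOH, 0 °C) comes back to the route at 9.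

3. Step 6. The Lewis-acidic catalyst may promote loss of water from the dihydronaphthalenol (aromatisation) before oxygen transfer, or facial control may be incomplete. The fallback replaces metal-directed oxygen transfer by iodocarbonate cyclisation and sets out from 7: Boc2O with DMAP (MeCN, rt) should give tert-butyl (1S)-8-(benzyloxy)-3-phenyl-1,2-dihydronaphthalen-1-yl carbonate F5. IBr (toluene, −85 °C) should close the six-membered cyclic carbonate onto C3 from the face of the C1 oxygen, with iodine anti at C4, giving (1S,3S,4R)-8-(benzyloxy)-4-iodo-3-phenyl-1,2,3,4-tetrahydronaphthalene-1,3-diyl carbonate F6. K2CO3 in MeOH then frees the C3 alkoxide, which displaces iodide with inversion and comes back to the route at 8.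

Further compounds
F1 | step 15 | 6-(4,5-dihydroxy-2-phenylnaphthalen-1-yl)-3-[(phenylamino)methylidene]-2H-pyran-2,4(3H)-dione | O=C1C=C(-c2c(-c3ccccc3)cc(O)c3c(O)cccc23)OC(=O)C1=CNc1ccccc1
F2 | step 15 | 6-[(1R,2R)-2,5-dihydroxy-4-oxo-2-phenyl-1,2,3,4-tetrahydronaphthalen-1-yl]-3-{[6-(4,5-dihydroxy-2-phenylnaphthalen-1-yl)-2,4-dioxo-2H-pyran-3(4H)-ylidene]methyl}-4-hydroxy-2H-pyran-2-one | O=C1C[C@](O)(c2ccccc2)[C@H](c2cc(O)c(C=C3C(=O)C=C(-c4c(-c5ccccc5)cc(O)c5c(O)cccc45)OC3=O)c(=O)o2)c2cccc(O)c21
F3 | step 7 | (1S,3R,4R)-8-(benzyloxy)-4-ethenyl-3-phenyl-1,2,3,4-tetrahydronaphthalene-1,3-diol | O[C@H]1C[C@](O)(c2ccccc2)[C@H](C=C)c2cccc(OCc3ccccc3)c21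
F4 | step 7 | (1R,2R,4S)-5-(benzyloxy)-2,4-dihydroxy-2-phenyl-1,2,3,4-tetrahydronaphthalene-1-carbaldehyde | O[C@H]1C[C@](O)(c2ccccc2)[C@H](C=O)c2cccc(OCc3ccccc3)c21
F5 | step 6 | tert-butyl (1S)-8-(benzyloxy)-3-phenyl-1,2-dihydronaphthalen-1-yl carbonate | CC(C)(C)OC(=O)O[C@H]1CC(c2ccccc2)=Cc2cccc(OCc3ccccc3)c21
F6 | step 6 | (1S,3S,4R)-8-(benzyloxy)-4-iodo-3-phenyl-1,2,3,4-tetrahydronaphthalene-1,3-diyl carbonate | O1[C@H]2C[C@](OC1=O)(c1ccccc1)[C@H](I)c1cccc(OCc3ccccc3)c12
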